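**Retrosynthetic overview**
1. Target ⇒ C8 alcohol + (Z)-2-(acetoxymethyl)but-2-enoic acid (C8–O ester bond); C11=C13 ⇒ C11 phosphonate + formaldehyde (Horner–Wadsworth–Emmons); C8 carbinol ⇒ C8 ketone, reduced under direction of the C10 hydroxyl.
2. Ten-membered ring C1–C10 ⇒ open chain by cutting C7–C8: the C8 acyl radical from a phenyl selenoester adds to C7 of the C6 butenolide. The γ-lactone ring (O–C6–C7–C11–C12) is made first, the carbocycle second.
3. Feature used: the oxygenated C8 is bonded to C7, the β-carbon of the C12 lactone carbonyl (C8–C7–C11–C12, 1,4-dioxygenated, two acceptor carbons), so the bond is made by radical union. A diethyl phosphonate on C11 is added as activating group, because with the plain butenolide 6-exo attack of the same radical on C3=C4 is expected to win; the phosphonate later brings in C13.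
4. Butenolide ⇒ C6–C7 epoxide [(S)-epichlorohydrin, C5–C7] + triethyl phosphonoacetate (C11, C12); C4–C5 ⇒ alkenyllithium from a (Z)-2-iodoallyl silyl ether, its C3=C4 geometry fixed by Wittig homologation and α-iodination of the enal.
5. C1–C3 and C8–C10 with the C10 carbinol ⇒ (R)-linalool (vinyl group → C8 by hydroboration, prenyl group → C3 aldehyde by ozonolysis).

Key step: step 15

Remark: atoms carry germacrane labels (ring C1–C10; lactone C11, C12 carbonyl, C13 methylene; C14 methyl on C10; C15 hydroxymethyl on C4). (R)-Linalool and (S)-epichlorohydrin are assumed to be of high enantiomeric purity, since C10 and C6 are carried over from them unchanged.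

**Step 1**
Reactants: 1 (R)-linalool
Product: 3 (3R)-3,7-dimethyloct-6-ene-1,3-diol, via alkylborane 2 (not isolated)
Conditions: 9-BBN (2.2 equiv), THF, 0 °C to rt; then NaOH (3 M aq), H2O2 (30% aq), 0 °C to rt
Reagents that add atoms: hydrogen peroxide, OO
Why: Hydroboration–oxidation with the bulky dialkylborane should place boron on the terminal carbon of the vinyl group and leave the trisubstituted alkene and C10 untouched.

**Step 2**
Reactants: 3 (3R)-3,7-dimethyloct-6-ene-1,3-diol
Product: 4 (4R)-2,2,4-trimethyl-4-(4-methylpent-3-en-1-yl)-1,3-dioxane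
Conditions: Me2C(OMe)2, PPTS (cat.), CH2Cl2, rt
Reagents that add atoms: 2,2-dimethoxypropane, COC(C)(C)OC
Why: Acid-catalysed transacetalisation should tie the C8 and C10 hydroxyls into one six-membered isopropylidene acetal that withstands the organolithium, hydride and enolate steps ahead.

**Step 3**
Reactants: 4 acetonide
Product: 6 3-[(4R)-2,2,4-trimethyl-1,3-dioxan-4-yl]propanal, via ozonide 5 (not isolated)
Conditions: O3, CH2Cl2, −78 °C; then PPh3, −78 °C to rt
Reagents that add atoms: ozone, [O-][O+]=O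
Why: Ozonolysis with reductive work-up cleaves the only alkene and unveils C3 as the aldehyde.

**Step 4**
Reactants: 6 C3 aldehyde
Product: 7 (2E)-5-[(4R)-2,2,4-trimethyl-1,3-dioxan-4-yl]pent-2-enal
Conditions: Ph3P=CHCHO (1.2 equiv), toluene, 80 °C
Reagents that add atoms: (triphenylphosphoranylidene)acetaldehyde, O=CC=P(c1ccccc1)(c1ccccc1)c1ccccc1
Why: Wittig olefination with the stabilised formyl ylide should give the (E)-enal and adds C4 and C15.

**Step 5**
Reactants: 7 (E)-enal
Product: 8 (2Z)-2-iodo-5-[(4R)-2,2,4-trimethyl-1,3-dioxan-4-yl]pent-2-enal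
Conditions: I2, K2CO3, DMAP (0.2 equiv), THF/H2O (1:1), rt
Reagents that add atoms: iodine, [I][I]
Why: Amine-catalysed α-iodination (Morita–Baylis–Hillman-type addition, iodination, elimination) should give the (Z)-α-iodoenal with the chain trans to the formyl group, which fixes the C3=C4 geometry with iodine on the side of C2.

**Step 6**
Reactants: 8 α-iodoenal
Product: 9 (2Z)-2-iodo-5-[(4R)-2,2,4-trimethyl-1,3-dioxan-4-yl]pent-2-en-1-ol
Conditions: NaBH4, CeCl3·7H2O, MeOH, −20 °C
Reagents that add atoms: none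
Why: Luche 1,2-reduction should give the allylic alcohol without touching the carbon–iodine bond or the alkene geometry.

**Step 7**
Reactants: 9 iodo allylic alcohol
Product: 10 tert-butyl({(2Z)-2-iodo-5-[(4R)-2,2,4-trimethyl-1,3-dioxan-4-yl]pent-2-en-1-yl}oxy)diphenylsilane
Conditions: TBDPSCl, imidazole, DMF, 0 °C to rt
Reagents that add atoms: tert-butyl(chloro)diphenylsilane, CC(C)(C)[Si](Cl)(c1ccccc1)c1ccccc1
Why: Silylation of the primary alcohol with a group that outlasts aqueous acetic acid (step 12) and is removed last with fluoride.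

**Step 8**
Reactants: 10 alkenyl iodide; 11 (S)-epichlorohydrin
Product: 14 (2S)-2-[(2E)-2-{[tert-butyl(diphenyl)silyl]oxymethyl}-5-[(4R)-2,2,4-trimethyl-1,3-dioxan-4-yl]pent-2-en-1-yl]oxirane, via alkenyllithium 12 (not isolated), via chlorohydrin 13 (not isolated)
Conditions: t-BuLi (2.1 equiv), Et2O, −78 °C; 11, BF3·OEt2, −78 °C; aqueous work-up; then K2CO3, MeOH, rt
Reagents that add atoms: none
Why: Iodine–lithium exchange with retention of alkene geometry, BF3-promoted epoxide opening at the CH2 terminus (new C4–C5 bond) and Williamson-type closure of the chlorohydrin should give the terminal C6–C7 epoxide; C6 comes from 11 and keeps its C–O bond throughout, so its configuration is retained.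

**Step 9**
Reactants: 14 epoxide; 15 triethyl phosphonoacetate
Product: 16 diethyl {(5S)-5-[(2E)-2-{[tert-butyl(diphenyl)silyl]oxymethyl}-5-[(4R)-2,2,4-trimethyl-1,3-dioxan-4-yl]pent-2-en-1-yl]-2-oxooxolan-3-yl}phosphonate (both C11 epimers)
Conditions: 15, NaH, toluene, 0 °C to rt; then 14, 100 °C; AcOH quench
Reagents that add atoms: none
Why: Epoxide alkylation by the phosphonoacetate carbanion at the terminal carbon C7, followed by lactonisation of the C6 alkoxide onto the ethyl ester, should give the α-phosphono γ-lactone; C6 is untouched and the C11 mixture is of no consequence.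

**Step 10**
Reactants: 16 α-phosphono lactone
Product: 17 diethyl {(5S)-5-[(2E)-2-{[tert-butyl(diphenyl)silyl]oxymethyl}-5-[(4R)-2,2,4-trimethyl-1,3-dioxan-4-yl]pent-2-en-1-yl]-2-oxo-3-(phenylselanyl)oxolan-3-yl}phosphonate (both C11 epimers)
Conditions: NaH, THF, 0 °C; PhSeCl (1.05 equiv), −78 °C
Reagents that add atoms: benzeneselenenyl chloride, Cl[Se]c1ccccc1
Why: Selenenylation of the preformed phosphonate-stabilised enolate at C11 is much faster than addition of the selenenyl chloride to the C3=C4 alkene.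

**Step 11**
Reactants: 17 α-seleno lactone
Product: 19 diethyl {(5S)-5-[(2E)-2-{[tert-butyl(diphenyl)silyl]oxymethyl}-5-[(4R)-2,2,4-trimethyl-1,3-dioxan-4-yl]pent-2-en-1-yl]-2-oxo-2,5-dihydrofuran-3-yl}phosphonate, via selenoxide 18 (not isolated)
Conditions: NaIO4 (2.2 equiv), NaHCO3, THF/H2O, 0 °C to rt
Reagents that add atoms: none
Why: Selenoxide syn-elimination can only use the C7 hydrogens and should give the C7=C11 double bond of the 3-phosphoryl butenolide; periodate is chosen because it does not epoxidise either alkene.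

**Step 12**
Reactants: 19 butenolide acetonide
Product: 20 diethyl {(5S)-5-[(2E,6R)-2-{[tert-butyl(diphenyl)silyl]oxymethyl}-6,8-dihydroxy-6-methyloct-2-en-1-yl]-2-oxo-2,5-dihydrofuran-3-yl}phosphonate
Conditions: AcOH/THF/H2O (3:1:1), 40 °C
Reagents that add atoms: none
Why: Acid hydrolysis of the isopropylidene acetal frees the C8 and C10 hydroxyls, while the silyl ether and the butenolide are stable to aqueous acetic acid.

**Step 13**
Reactants: 20 diol
Product: 21 (3R,6E)-7-{[tert-butyl(diphenyl)silyl]oxymethyl}-8-[(2S)-4-(diethoxyphosphoryl)-5-oxo-2,5-dihydrofuran-2-yl]-3-hydroxy-3-methyloct-6-enoic acid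
Conditions: TEMPO (0.2 equiv), PhI(OAc)2 (2.5 equiv), MeCN/pH 7 buffer (1:1), rt
Reagents that add atoms: water, O
Why: Oxoammonium-mediated oxidation takes the primary C8 alcohol through the aldehyde hydrate to the acid, and the tertiary C10 hydroxyl cannot be oxidised.

**Step 14**
Reactants: 21 β-hydroxy acid
Product: 22 Se-phenyl (3R,6E)-7-{[tert-butyl(diphenyl)silyl]oxymethyl}-8-[(2S)-4-(diethoxyphosphoryl)-5-oxo-2,5-dihydrofuran-2-yl]-3-hydroxy-3-methyloct-6-eneselenoate
Conditions: N-(phenylselanyl)phthalimide (1.5 equiv), Bu3P (1.5 equiv, added slowly), CH2Cl2, −30 °C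
Reagents that add atoms: N-(phenylselanyl)phthalimide, O=C1c2ccccc2C(=O)N1[Se]c1ccccc1
Why: Selenoesterification through the acyloxyphosphonium salt leaves the tertiary hydroxyl alone, and since hetero-Michael addition of selenolate or phosphine to the doubly activated alkene is reversible, slow addition of the phosphine at low temperature should channel selenium into the acyl selenide.

**Step 15**
Reactants: 22 selenoester
Product: 23 diethyl [(3aR,6R,9E,11aS)-10-{[tert-butyl(diphenyl)silyl]oxymethyl}-6-hydroxy-6-methyl-2,4-dioxo-2,3,3a,4,5,6,7,8,11,11a-decahydrocyclodeca[b]furan-3-yl]phosphonate (C8 ketone; trans-fused 12,6-lactone; both C11 epimers)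
Conditions: (Me3Si)3SiH (1.5 equiv) and 2,2'-azobis(4-methoxy-2,4-dimethylvaleronitrile) (0.3 equiv) added by syringe pump over 10 h to 22 in degassed benzene (2 mM), 35 °C
Reagents that add atoms: none
Why: The silyl radical abstracts the phenylselanyl group, the nucleophilic C8 acyl radical adds to C7 (the β-carbon of the butenolide, made doubly electron-poor by the C12 carbonyl and the C11 phosphonate), and the C11 radical takes hydrogen from the silane; this is acyl radical conjugate addition from a selenoester, the known macrocyclisation type onto electron-poor alkenes. The ring C1–C10 closes in the 10-exo-trig mode, with C11 outside the new ring. The new stereocentre C7 is controlled by C6: the radical should add to the butenolide face opposite to the C5 substituent, which places C8 trans to C5 (trans-fused lactone), and C11 forms as a mixture that is erased in step 17. The step needs chemoselectivity for C7 over 6-exo attack on C3 of the unactivated C3=C4 alkene, over hydrogen transfer to the acyl radical and over loss of CO. The phosphonate is there to raise the rate of addition at C7 well above that of a plain butenolide, and slow addition of the silane at high dilution and 35 °C keeps reduction and decarbonylation slow. An azo initiator is used in place of Et3B/air because ethyl radicals would add to the activated alkene.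

**Step 16**
Reactants: 23 β-hydroxy ketone
Product: 24 diethyl [(3aS,4S,6R,9E,11aS)-10-{[tert-butyl(diphenyl)silyl]oxymethyl}-4,6-dihydroxy-6-methyl-2-oxo-2,3,3a,4,5,6,7,8,11,11a-decahydrocyclodeca[b]furan-3-yl]phosphonate (both C11 epimers)
Conditions: Me4NBH(OAc)3 (5 equiv), MeCN/AcOH (1:1), −30 °C
Reagents that add atoms: none
Why: Evans–Saksena reduction, in which the C10 hydroxyl binds boron and hydride is delivered through a six-membered chair, should set C8 as the 8,10-anti diol (8S), provided the chair with the ring bonds C8–C7 and C10–C1 equatorial is the reactive one.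

**Step 17**
Reactants: 24 α-phosphono lactone diol
Product: 25 (3aS,4S,6R,9E,11aS)-10-{[tert-butyl(diphenyl)silyl]oxymethyl}-4,6-dihydroxy-6-methyl-3-methylidene-3a,4,5,6,7,8,11,11a-octahydrocyclodeca[b]furan-2(3H)-one
Conditions: K2CO3, HCHO (37% aq), THF, 0 °C
Reagents that add atoms: formaldehyde, C=O
Why: Horner–Wadsworth–Emmons olefination of the α-phosphono lactone with formaldehyde installs C13 as the exocyclic methylene under carbonate, removing the C11 stereocentre without strong base or hydroxyl protection.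

**Step 18**
Reactants: 26 (E)-crotonaldehyde
Product: 27 (2Z)-2-iodobut-2-enal
Conditions: I2, K2CO3, DMAP (0.2 equiv), THF/H2O (1:1), rt
Reagents that add atoms: iodine, [I][I]
Why: The same amine-catalysed α-iodination as in step 5 should keep the methyl group trans to the formyl group, so iodine ends cis to methyl.

**Step 19**
Reactants: 27 (2Z)-2-iodobut-2-enal
Product: 28 (2Z)-2-iodobut-2-en-1-ol
Conditions: NaBH4, CeCl3·7H2O, MeOH, 0 °C
Reagents that add atoms: none
Why: Luche 1,2-reduction of the enal with the alkenyl iodide left intact.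

**Step 20**
Reactants: 28 (2Z)-2-iodobut-2-en-1-ol
Product: 30 (2Z)-2-(hydroxymethyl)but-2-enoic acid, via dilithio species 29 (not isolated)
Conditions: t-BuLi (3.1 equiv), Et2O, −78 °C; CO2, −78 °C to rt; 1 M HCl
Reagents that add atoms: carbon dioxide, O=C=O
Why: Deprotonation of the hydroxyl and iodine–lithium exchange give the O,C-dilithio species, whose carboxylation with retention places the carboxyl group cis to the methyl group, i.e. the (Z)-acid.

**Step 21**
Reactants: 30 (2Z)-2-(hydroxymethyl)but-2-enoic acid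
Product: 31 (2Z)-2-(acetoxymethyl)but-2-enoic acid
Conditions: Ac2O, pyridine, CH2Cl2, 0 °C to rt; then H2O
Reagents that add atoms: acetic anhydride, CC(=O)OC(C)=O
Why: O-Acetylation of the primary alcohol, with any mixed anhydride at the carboxyl group hydrolysed in the aqueous work-up.

**Step 22**
Reactants: 25 α-methylene lactone diol; 31 (2Z)-2-(acetoxymethyl)but-2-enoic acid
Product: 33 (3aR,4S,6R,9E,11aS)-10-{[tert-butyl(diphenyl)silyl]oxymethyl}-6-hydroxy-6-methyl-3-methylidene-2-oxo-2,3,3a,4,5,6,7,8,11,11a-decahydrocyclodeca[b]furan-4-yl (2Z)-2-(acetoxymethyl)but-2-enoate, via mixed anhydride 32 (not isolated)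
Conditions: 31, 2,4,6-Cl3C6H2COCl, Et3N, toluene, rt; then 25, toluene, 75 °C
Reagents that add atoms: none
Why: Yamaguchi esterification run without a nucleophilic catalyst should acylate only the secondary C8 hydroxyl (the tertiary C10 hydroxyl is too hindered) and keep the (Z)-enoate and its allylic acetate intact.

**Step 23**
Reactants: 33 silyl-protected ester
Product: 34 target, (3aR,4S,6R,9E,11aS)-6-hydroxy-10-(hydroxymethyl)-6-methyl-3-methylidene-2-oxo-2,3,3a,4,5,6,7,8,11,11a-decahydrocyclodeca[b]furan-4-yl (2Z)-2-(acetoxymethyl)but-2-enoate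
Conditions: HF·pyridine, pyridine, THF, 0 °C to rt
Reagents that add atoms: none
Why: Fluoride desilylation of the primary silyl ether under buffered acidic conditions that spare the acetate, the enoate, the α-methylene lactone and the tertiary alcohol.

**Compound list**
1 | (R)-linalool, (3R)-3,7-dimethylocta-1,6-dien-3-ol | CC(C)=CCC[C@@](C)(O)C=C | starting material
2 | B-[(3S)-3-hydroxy-3,7-dimethyloct-6-en-1-yl]-9-borabicyclo[3.3.1]nonane | CC(C)=CCC[C@@](C)(O)CCB1C2CCCC1CCC2 | intermediate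
3 | (3R)-3,7-dimethyloct-6-ene-1,3-diol | CC(C)=CCC[C@@](C)(O)CCO | intermediate
4 | (4R)-2,2,4-trimethyl-4-(4-methylpent-3-en-1-yl)-1,3-dioxane | CC(C)=CCC[C@@]1(C)OC(C)(C)OCC1 | intermediate
5 | 3,3-dimethyl-5-{2-[(4R)-2,2,4-trimethyl-1,3-dioxan-4-yl]ethyl}-1,2,4-trioxolane (ozonide, mixture at the trioxolane CH) | CC1(C)OOC(CC[C@@]2(C)OC(C)(C)OCC2)O1 | intermediate
6 | 3-[(4R)-2,2,4-trimethyl-1,3-dioxan-4-yl]propanal | O=CCC[C@@]1(C)OC(C)(C)OCC1 | intermediate
7 | (2E)-5-[(4R)-2,2,4-trimethyl-1,3-dioxan-4-yl]pent-2-enal | O=C/C=C/CC[C@@]1(C)OC(C)(C)OCC1 | intermediate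
8 | (2Z)-2-iodo-5-[(4R)-2,2,4-trimethyl-1,3-dioxan-4-yl]pent-2-enal | O=C/C(I)=C/CC[C@@]1(C)OC(C)(C)OCC1 | intermediate
9 | (2Z)-2-iodo-5-[(4R)-2,2,4-trimethyl-1,3-dioxan-4-yl]pent-2-en-1-ol | OC/C(I)=C/CC[C@@]1(C)OC(C)(C)OCC1 | intermediate
10 | tert-butyl({(2Z)-2-iodo-5-[(4R)-2,2,4-trimethyl-1,3-dioxan-4-yl]pent-2-en-1-yl}oxy)diphenylsilane | CC(C)(C)[Si](c1ccccc1)(c1ccccc1)OC/C(I)=C/CC[C@@]1(C)OC(C)(C)OCC1 | intermediate
11 | (S)-epichlorohydrin, (2S)-2-(chloromethyl)oxirane | ClC[C@@H]1CO1 | starting material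
12 | alkenyllithium from 10 (lithium on C4, cis to C2) | [Li]/C(CO[Si](c1ccccc1)(c1ccccc1)C(C)(C)C)=C\CC[C@@]1(C)OC(C)(C)OCC1 | intermediate
13 | (2S,4E)-4-{[tert-butyl(diphenyl)silyl]oxymethyl}-1-chloro-7-[(4R)-2,2,4-trimethyl-1,3-dioxan-4-yl]hept-4-en-2-ol | ClC[C@@H](O)C/C(CO[Si](c1ccccc1)(c1ccccc1)C(C)(C)C)=C\CC[C@@]1(C)OC(C)(C)OCC1 | intermediate
14 | (2S)-2-[(2E)-2-{[tert-butyl(diphenyl)silyl]oxymethyl}-5-[(4R)-2,2,4-trimethyl-1,3-dioxan-4-yl]pent-2-en-1-yl]oxirane | C1O[C@H]1C/C(CO[Si](c2ccccc2)(c3ccccc3)C(C)(C)C)=C\CC[C@@]4(C)OC(C)(C)OCC4 | intermediate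
15 | triethyl phosphonoacetate | CCOC(=O)CP(=O)(OCC)OCC | starting material
16 | diethyl {(5S)-5-[(2E)-2-{[tert-butyl(diphenyl)silyl]oxymethyl}-5-[(4R)-2,2,4-trimethyl-1,3-dioxan-4-yl]pent-2-en-1-yl]-2-oxooxolan-3-yl}phosphonate (C11 epimers) | O=C1O[C@H](CC1P(=O)(OCC)OCC)C/C(CO[Si](c2ccccc2)(c3ccccc3)C(C)(C)C)=C\CC[C@@]4(C)OC(C)(C)OCC4 | intermediate
17 | diethyl {(5S)-5-[(2E)-2-{[tert-butyl(diphenyl)silyl]oxymethyl}-5-[(4R)-2,2,4-trimethyl-1,3-dioxan-4-yl]pent-2-en-1-yl]-2-oxo-3-(phenylselanyl)oxolan-3-yl}phosphonate (C11 epimers) | O=C1O[C@H](CC1([Se]c2ccccc2)P(=O)(OCC)OCC)C/C(CO[Si](c3ccccc3)(c4ccccc4)C(C)(C)C)=C\CC[C@@]5(C)OC(C)(C)OCC5 | intermediate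
18 | Se-oxide of 17 (selenoxide) | O=C1O[C@H](CC1([Se](=O)c2ccccc2)P(=O)(OCC)OCC)C/C(CO[Si](c3ccccc3)(c4ccccc4)C(C)(C)C)=C\CC[C@@]5(C)OC(C)(C)OCC5 | intermediate
19 | diethyl {(5S)-5-[(2E)-2-{[tert-butyl(diphenyl)silyl]oxymethyl}-5-[(4R)-2,2,4-trimethyl-1,3-dioxan-4-yl]pent-2-en-1-yl]-2-oxo-2,5-dihydrofuran-3-yl}phosphonate | O=C1O[C@H](C=C1P(=O)(OCC)OCC)C/C(CO[Si](c2ccccc2)(c3ccccc3)C(C)(C)C)=C\CC[C@@]4(C)OC(C)(C)OCC4 | intermediate
20 | diethyl {(5S)-5-[(2E,6R)-2-{[tert-butyl(diphenyl)silyl]oxymethyl}-6,8-dihydroxy-6-methyloct-2-en-1-yl]-2-oxo-2,5-dihydrofuran-3-yl}phosphonate | O=C1O[C@H](C=C1P(=O)(OCC)OCC)C/C(CO[Si](c2ccccc2)(c3ccccc3)C(C)(C)C)=C\CC[C@@](C)(O)CCO | intermediate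
21 | (3R,6E)-7-{[tert-butyl(diphenyl)silyl]oxymethyl}-8-[(2S)-4-(diethoxyphosphoryl)-5-oxo-2,5-dihydrofuran-2-yl]-3-hydroxy-3-methyloct-6-enoic acid | O=C1O[C@H](C=C1P(=O)(OCC)OCC)C/C(CO[Si](c2ccccc2)(c3ccccc3)C(C)(C)C)=C\CC[C@@](C)(O)CC(=O)O | intermediate
22 | Se-phenyl (3R,6E)-7-{[tert-butyl(diphenyl)silyl]oxymethyl}-8-[(2S)-4-(diethoxyphosphoryl)-5-oxo-2,5-dihydrofuran-2-yl]-3-hydroxy-3-methyloct-6-eneselenoate (key-step precursor) | O=C1O[C@H](C=C1P(=O)(OCC)OCC)C/C(CO[Si](c2ccccc2)(c3ccccc3)C(C)(C)C)=C\CC[C@@](C)(O)CC(=O)[Se]c4ccccc4 | intermediate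
23 | diethyl [(3aR,6R,9E,11aS)-10-{[tert-butyl(diphenyl)silyl]oxymethyl}-6-hydroxy-6-methyl-2,4-dioxo-2,3,3a,4,5,6,7,8,11,11a-decahydrocyclodeca[b]furan-3-yl]phosphonate (key-step product, C11 epimers) | CCOP(=O)(OCC)C1C(=O)O[C@H]2C/C(CO[Si](c3ccccc3)(c4ccccc4)C(C)(C)C)=C\CC[C@@](C)(O)CC(=O)[C@H]12 | intermediate
24 | diethyl [(3aS,4S,6R,9E,11aS)-10-{[tert-butyl(diphenyl)silyl]oxymethyl}-4,6-dihydroxy-6-methyl-2-oxo-2,3,3a,4,5,6,7,8,11,11a-decahydrocyclodeca[b]furan-3-yl]phosphonate (C11 epimers) | CCOP(=O)(OCC)C1C(=O)O[C@H]2C/C(CO[Si](c3ccccc3)(c4ccccc4)C(C)(C)C)=C\CC[C@@](C)(O)C[C@H](O)[C@H]12 | intermediate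
25 | (3aS,4S,6R,9E,11aS)-10-{[tert-butyl(diphenyl)silyl]oxymethyl}-4,6-dihydroxy-6-methyl-3-methylidene-3a,4,5,6,7,8,11,11a-octahydrocyclodeca[b]furan-2(3H)-one | C=C1C(=O)O[C@H]2C/C(CO[Si](c3ccccc3)(c4ccccc4)C(C)(C)C)=C\CC[C@@](C)(O)C[C@H](O)[C@H]12 | intermediate
26 | (E)-crotonaldehyde | C/C=C/C=O | starting material
27 | (2Z)-2-iodobut-2-enal | C/C=C(\I)C=O | intermediate
28 | (2Z)-2-iodobut-2-en-1-ol | C/C=C(\I)CO | intermediate
29 | O,C-dilithio derivative of 28 (lithium alkoxide, lithium on C2 cis to methyl) | C/C=C(\[Li])CO[Li] | intermediate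
30 | (2Z)-2-(hydroxymethyl)but-2-enoic acid | C/C=C(\C(=O)O)CO | intermediate
31 | (2Z)-2-(acetoxymethyl)but-2-enoic acid | C/C=C(\C(=O)O)COC(C)=O | intermediate
32 | (2Z)-2-(acetoxymethyl)but-2-enoic 2,4,6-trichlorobenzoic anhydride | C/C=C(\C(=O)OC(=O)c1c(Cl)cc(Cl)cc1Cl)COC(C)=O | intermediate
33 | (3aR,4S,6R,9E,11aS)-10-{[tert-butyl(diphenyl)silyl]oxymethyl}-6-hydroxy-6-methyl-3-methylidene-2-oxo-2,3,3a,4,5,6,7,8,11,11a-decahydrocyclodeca[b]furan-4-yl (2Z)-2-(acetoxymethyl)but-2-enoate | C=C1C(=O)O[C@H]2C/C(CO[Si](c3ccccc3)(c4ccccc4)C(C)(C)C)=C\CC[C@@](C)(O)C[C@H](OC(=O)/C(=C\C)COC(C)=O)[C@H]12 | intermediate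
34 | CNP0313132.1, (3aR,4S,6R,9E,11aS)-6-hydroxy-10-(hydroxymethyl)-6-methyl-3-methylidene-2-oxo-2,3,3a,4,5,6,7,8,11,11a-decahydrocyclodeca[b]furan-4-yl (2Z)-2-(acetoxymethyl)but-2-enoate | C=C1C(=O)O[C@H]2C/C(CO)=C\CC[C@@](C)(O)C[C@H](OC(=O)/C(=C\C)COC(C)=O)[C@H]12 | target

**Step count**
Total: 23 steps. Longest linear sequence: 19 steps (steps 1–17, 22 and 23); the side-chain acid takes steps 18–21 and joins at step 22.

**The three steps most likely to fail**

1. Step 15 (key step). The C8 acyl radical may be captured by 6-exo addition to C3 of the C3=C4 alkene, reduced by the silane, or lose CO before the slow ten-membered closure. The C11 radical may also attack C3=C4 across the new ring before it is reduced, and addition to the C7 face on the side of C5 would give the cis-fused lactone. The fallback forms the same C7–C8 bond by polar acyl-anion chemistry, which has no counterpart of the radical attack on the unactivated alkene. It sets out from diol 20, which would be oxidised only to the aldehyde stage (TEMPO, PhI(OAc)2, dry CH2Cl2) to give diethyl {(5S)-5-[(2E,6R)-2-{[tert-butyl(diphenyl)silyl]oxymethyl}-6-hydroxy-6-methyl-8-oxooct-2-en-1-yl]-2-oxo-2,5-dihydrofuran-3-yl}phosphonate F1. An intramolecular Stetter reaction (3-benzyl-5-(2-hydroxyethyl)-4-methylthiazolium chloride, Et3N, dioxane, 60 °C, high dilution) would then add the C8 carbene adduct to C7 of the phosphono-butenolide. The route is rejoined at ketone 23.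

2. Step 16. The face of hydride attack may be decided by the conformation of the ten-membered ring, or by the alternative chair with the C10 methyl group equatorial, which would give poor facial selectivity or the 8-epimer. The fallback corrects C8 by inversion at the esterification. It sets out from ketone 23, which would be reduced with an external hydride on the boron chelate (Et2BOMe, NaBH4, THF/MeOH, −78 °C; Narasaka–Prasad) to make diethyl [(3aS,4R,6R,9E,11aS)-10-{[tert-butyl(diphenyl)silyl]oxymethyl}-4,6-dihydroxy-6-methyl-2-oxo-2,3,3a,4,5,6,7,8,11,11a-decahydrocyclodeca[b]furan-3-yl]phosphonate F2 the main isomer. Olefination as in step 17 would give (3aS,4R,6R,9E,11aS)-10-{[tert-butyl(diphenyl)silyl]oxymethyl}-4,6-dihydroxy-6-methyl-3-methylidene-3a,4,5,6,7,8,11,11a-octahydrocyclodeca[b]furan-2(3H)-one F3. Mitsunobu esterification of F3 with acid 31 (PPh3, DIAD, toluene, 0 °C) would invert C8 and needs no acyl activation. The route is rejoined at ester 33.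

3. Step 22. While the acid is activated, the (Z)-enoate may isomerise to the (E)-isomer or lose its allylic acetate by SN2′ substitution, and acylation of the hindered C8 hydroxyl may be slow enough to let these processes win. The fallback brings in the acetate only after the ester bond is made. It sets out from acid 30, which would be bis-silylated (TESCl, imidazole, DMF) to triethylsilyl (2Z)-2-{[(triethylsilyl)oxy]methyl}but-2-enoate F4. Cleavage of the silyl ester on K2CO3/MeOH–H2O work-up would give (2Z)-2-{[(triethylsilyl)oxy]methyl}but-2-enoic acid F5. Esterification of 25 with F5 under the conditions of step 22 would give the C8 ester carrying the CH2OSiEt3 group, F6. PPTS in MeOH would free the primary side-chain hydroxyl to give hydroxy ester F7, with the tert-butyldiphenylsilyl ether retained. Ac2O/pyridine would then acetylate only this primary hydroxyl. The route is rejoined at ester 33.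

**Further compounds**
F1 | step 15 | diethyl {(5S)-5-[(2E,6R)-2-{[tert-butyl(diphenyl)silyl]oxymethyl}-6-hydroxy-6-methyl-8-oxooct-2-en-1-yl]-2-oxo-2,5-dihydrofuran-3-yl}phosphonate | O=C1O[C@H](C=C1P(=O)(OCC)OCC)C/C(CO[Si](c2ccccc2)(c3ccccc3)C(C)(C)C)=C\CC[C@@](C)(O)CC=O
F2 | step 16 | diethyl [(3aS,4R,6R,9E,11aS)-10-{[tert-butyl(diphenyl)silyl]oxymethyl}-4,6-dihydroxy-6-methyl-2-oxo-2,3,3a,4,5,6,7,8,11,11a-decahydrocyclodeca[b]furan-3-yl]phosphonate (8-epimer of 24) | CCOP(=O)(OCC)C1C(=O)O[C@H]2C/C(CO[Si](c3ccccc3)(c4ccccc4)C(C)(C)C)=C\CC[C@@](C)(O)C[C@@H](O)[C@H]12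
F3 | step 16 | (3aS,4R,6R,9E,11aS)-10-{[tert-butyl(diphenyl)silyl]oxymethyl}-4,6-dihydroxy-6-methyl-3-methylidene-3a,4,5,6,7,8,11,11a-octahydrocyclodeca[b]furan-2(3H)-one (8-epimer of 25) | C=C1C(=O)O[C@H]2C/C(CO[Si](c3ccccc3)(c4ccccc4)C(C)(C)C)=C\CC[C@@](C)(O)C[C@@H](O)[C@H]12
F4 | step 22 | triethylsilyl (2Z)-2-{[(triethylsilyl)oxy]methyl}but-2-enoate | C/C=C(\C(=O)O[Si](CC)(CC)CC)CO[Si](CC)(CC)CC
F5 | step 22 | (2Z)-2-{[(triethylsilyl)oxy]methyl}but-2-enoic acid | C/C=C(\C(=O)O)CO[Si](CC)(CC)CC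
F6 | step 22 | (3aR,4S,6R,9E,11aS)-10-{[tert-butyl(diphenyl)silyl]oxymethyl}-6-hydroxy-6-methyl-3-methylidene-2-oxo-2,3,3a,4,5,6,7,8,11,11a-decahydrocyclodeca[b]furan-4-yl (2Z)-2-{[(triethylsilyl)oxy]methyl}but-2-enoate | C=C1C(=O)O[C@H]2C/C(CO[Si](c3ccccc3)(c4ccccc4)C(C)(C)C)=C\CC[C@@](C)(O)C[C@H](OC(=O)/C(=C\C)CO[Si](CC)(CC)CC)[C@H]12
F7 | step 22 | (3aR,4S,6R,9E,11aS)-10-{[tert-butyl(diphenyl)silyl]oxymethyl}-6-hydroxy-6-methyl-3-methylidene-2-oxo-2,3,3a,4,5,6,7,8,11,11a-decahydrocyclodeca[b]furan-4-yl (2Z)-2-(hydroxymethyl)but-2-enoate | C=C1C(=O)O[C@H]2C/C(CO[Si](c3ccccc3)(c4ccccc4)C(C)(C)C)=C\CC[C@@](C)(O)C[C@H](OC(=O)/C(=C\C)CO)[C@H]12
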